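**Retrosynthetic overview**
- Feature: in ring C, C2 is an isolated CH bonded only to O1 and C3. The O1-C2 unit can therefore be carried in as an aryl methyl ether on ring A, and only the C2-C3 bond must be made.
- Key disconnection: C2-C3, formed when a rhodium carbene centred on C3 inserts into a methoxy C-H bond. This closes ring C as an isoflavanone, which is then dehydrogenated.
- The diazoketone comes from a deoxybenzoin by diazo transfer. The deoxybenzoin (C4-C4a bond) comes from acylation of symmetrical 1,3,5-trimethoxybenzene with bis-pivaloylated 2,4-dihydroxyphenylacetic acid.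
- End game: both ring A methyl ethers are cleaved and O7 is prenylated while 5-OH is chelated and ring B is still esterified. The pivalates are removed last.
- Ring order: rings A and B are bought; ring C is the only ring built.

Key step: step 4

Remark: the target has no stereocentre. C3 of the isoflavanone forms as a racemate and becomes sp2 in the next step, so no absolute control is planned.

Step 1
Reactants: 1 2,4-dihydroxyphenylacetic acid; 2 pivaloyl chloride
Product: 3 2,4-bis(pivaloyloxy)phenylacetic acid
Conditions: 2 (2.3 equiv), aq NaOH (3.6 equiv), THF-H2O, 0 °C, N2; then 1 M HCl to pH 2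
Reagents that add atoms: pivaloyl chloride 2, CC(C)(C)C(=O)Cl
Why: Schotten-Baumann O-acylation, in which both phenoxides take up the hindered acid chloride faster than it hydrolyses, and aqueous base reopens any mixed anhydride or benzofuran-2(3H)-one formed at the carboxyl group, so the material should funnel to the free acid on acidification.

Step 2
Reactants: 3 2,4-bis(pivaloyloxy)phenylacetic acid; 4 1,3,5-trimethoxybenzene
Product: 6 2-[2,4-bis(pivaloyloxy)phenyl]-1-(2,4,6-trimethoxyphenyl)ethanone, via acyl trifluoroacetate 5 (not isolated)
Conditions: TFAA (1.2 equiv), CH2Cl2, 0 °C; then 4 (1.2 equiv), 85% H3PO4 (10 mol%), 0 °C to rt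
Reagents that add atoms: trifluoroacetic anhydride, O=C(OC(=O)C(F)(F)F)C(F)(F)F (its trifluoroacetyl group is carried by 5 only and is absent from 6)
Why: Friedel-Crafts acylation through a mixed anhydride, which works because 4 is nucleophilic enough to react without a metal Lewis acid (sparing the ortho methyl ethers and the aryl esters) and its three equivalent positions allow only one ketone.

Step 3
Reactants: 6 2-[2,4-bis(pivaloyloxy)phenyl]-1-(2,4,6-trimethoxyphenyl)ethanone
Product: 7 2-diazo-2-[2,4-bis(pivaloyloxy)phenyl]-1-(2,4,6-trimethoxyphenyl)ethanone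
Conditions: 4-acetamidobenzenesulfonyl azide (1.3 equiv), DBU (1.5 equiv), MeCN, 0 °C to rt
Reagents that add atoms: 4-acetamidobenzenesulfonyl azide, CC(=O)Nc1ccc(cc1)S(=O)(=O)N=[N+]=[N-]
Why: Regitz diazo transfer, in which DBU deprotonates the methylene activated by both the ketone and ring B, the enolate adds to the terminal azide nitrogen and the adduct collapses to diazoketone and sulfonamide, while the hindered aryl pivalates should outlast the amidine base at this temperature.

Step 4
Reactants: 7 2-diazo-2-[2,4-bis(pivaloyloxy)phenyl]-1-(2,4,6-trimethoxyphenyl)ethanone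
Product: 8 rac-5,7-dimethoxy-2',4'-bis(pivaloyloxy)isoflavanone
Conditions: Rh2(O2CC7H15)4 (1 mol%), CH2Cl2, 4 Å MS, Ar, 40 °C, 7 added over 3 h
Reagents that add atoms: none
Why: Rh2(O2CC7H15)4 attacks the diazo carbon of 7, nitrogen leaves, and an electrophilic rhodium carbene results at C3, tempered by ring B as donor and the aroyl carbonyl as acceptor. A C-H bond of a flanking methoxy group, hydridic because the ether oxygen carries the developing positive charge, then adds across the carbene carbon in one asynchronous three-centre event that makes C2-C3 and frees the catalyst. The closest known reactions are the dirhodium-catalysed 1,6 C-H insertion of 2-alkoxyaryl diazoketones to chroman-4-ones, the C-H insertion cyclisation of alpha-aryl-alpha-diazoketones, and the intermolecular insertion of aryl-substituted carbenes into methyl ether C-H bonds. Ring C closes as a six-membered ring (C3, C4, C4a, C8a, O1, C2) in the 1,6 mode, the usual 1,5 mode being impossible on this side because the fifth atom is the oxygen itself. C3 becomes a stereocentre without control, since the catalyst is achiral and no other stereocentre is present, and the racemate is accepted because step 5 flattens C3. The step needs chemoselectivity, which the substrate and conditions secure in four ways: the acyl group on O2' offers no C-H next to oxygen for a five-membered insertion on ring B (the nearest tert-butyl C-H would need a seven-membered ring), methyl migrates so poorly that the five-membered oxonium ylide from a methoxy oxygen should revert to the carbene, the two ortho methoxy groups are equivalent so either gives 8, and slow addition under dry, oxygen-free conditions at 40 °C holds back dimerisation, O-H insertion and Wolff rearrangement.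

Step 5
Reactants: 8 rac-5,7-dimethoxy-2',4'-bis(pivaloyloxy)isoflavanone
Product: 9 5,7-dimethoxy-2',4'-bis(pivaloyloxy)isoflavone
Conditions: DDQ (1.5 equiv), 1,4-dioxane, reflux
Reagents that add atoms: none
Why: DDQ dehydrogenation of an isoflavanone, in which the enol of 8 passes the C2 hydride (activated by O1) to the quinone and loses its proton, so ring C becomes the 4H-chromen-4-one and the C3 stereocentre disappears with esters and methyl ethers untouched.

Step 6
Reactants: 9 5,7-dimethoxy-2',4'-bis(pivaloyloxy)isoflavone
Product: 10 5,7-dihydroxy-2',4'-bis(pivaloyloxy)isoflavone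
Conditions: BBr3 (6 equiv), CH2Cl2, -78 °C to rt; then ice-water
Reagents that add atoms: none
Why: Lewis acid ether cleavage, in which boron binds each methoxy oxygen (O5 first, helped by chelation to the C4 carbonyl) and bromide removes the methyl group by SN2, whereas an aryl pivalate has no sp3 C-O bond to attack and a shielded carbonyl carbon, so both esters should be kept.

Step 7
Reactants: 10 5,7-dihydroxy-2',4'-bis(pivaloyloxy)isoflavone; 11 prenyl bromide (1-bromo-3-methylbut-2-ene)
Product: 12 5-hydroxy-7-prenyloxy-2',4'-bis(pivaloyloxy)isoflavone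
Conditions: 11 (1.1 equiv), K2CO3 (1.2 equiv), dry acetone, rt to 40 °C
Reagents that add atoms: prenyl bromide 11, CC(C)=CCBr
Why: Williamson ether synthesis, selective because 7-OH is the only available acidic phenol (5-OH is locked in a hydrogen bond to the C4 carbonyl and both ring B oxygens are acylated), so about one equivalent of the allylic bromide should alkylate O7 alone by SN2.

Step 8
Reactants: 12 5-hydroxy-7-prenyloxy-2',4'-bis(pivaloyloxy)isoflavone
Product: 13 5,2',4'-trihydroxy-7-prenyloxyisoflavone (target)
Conditions: K2CO3 (3 equiv), MeOH-THF, 0 °C to rt, Ar; then 1 M HCl to pH 5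
Reagents that add atoms: none
Why: Base-mediated transesterification, in which methoxide attacks the aryl ester carbonyls and expels the good phenoxide leaving groups, and the prenyl aryl ether and the chromenone ring should stay intact when air is excluded and acidification is mild.

**Compound list**
1 | 2,4-dihydroxyphenylacetic acid | O=C(O)Cc1ccc(O)cc1O | starting material
2 | pivaloyl chloride | CC(C)(C)C(=O)Cl | starting material
3 | 2,4-bis(pivaloyloxy)phenylacetic acid | O=C(O)Cc1ccc(OC(=O)C(C)(C)C)cc1OC(=O)C(C)(C)C | intermediate
4 | 1,3,5-trimethoxybenzene | COc1cc(OC)cc(OC)c1 | starting material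
5 | 2,4-bis(pivaloyloxy)phenylacetic trifluoroacetic anhydride | O=C(Cc1ccc(OC(=O)C(C)(C)C)cc1OC(=O)C(C)(C)C)OC(=O)C(F)(F)F | intermediate
6 | 2-[2,4-bis(pivaloyloxy)phenyl]-1-(2,4,6-trimethoxyphenyl)ethanone | COc1cc(OC)c(C(=O)Cc2ccc(OC(=O)C(C)(C)C)cc2OC(=O)C(C)(C)C)c(OC)c1 | intermediate
7 | 2-diazo-2-[2,4-bis(pivaloyloxy)phenyl]-1-(2,4,6-trimethoxyphenyl)ethanone | COc1cc(OC)c(C(=O)C(=[N+]=[N-])c2ccc(OC(=O)C(C)(C)C)cc2OC(=O)C(C)(C)C)c(OC)c1 | intermediate
8 | rac-5,7-dimethoxy-2',4'-bis(pivaloyloxy)isoflavanone (racemate; the SMILES draws the 3S antipode only) | COc1cc(OC)c2c(c1)OC[C@H](c1ccc(OC(=O)C(C)(C)C)cc1OC(=O)C(C)(C)C)C2=O | intermediate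
9 | 5,7-dimethoxy-2',4'-bis(pivaloyloxy)isoflavone | COc1cc(OC)c2c(=O)c(-c3ccc(OC(=O)C(C)(C)C)cc3OC(=O)C(C)(C)C)coc2c1 | intermediate
10 | 5,7-dihydroxy-2',4'-bis(pivaloyloxy)isoflavone | Oc1cc(O)c2c(=O)c(-c3ccc(OC(=O)C(C)(C)C)cc3OC(=O)C(C)(C)C)coc2c1 | intermediate
11 | prenyl bromide (1-bromo-3-methylbut-2-ene) | CC(C)=CCBr | starting material
12 | 5-hydroxy-7-prenyloxy-2',4'-bis(pivaloyloxy)isoflavone | CC(C)=CCOc1cc(O)c2c(=O)c(-c3ccc(OC(=O)C(C)(C)C)cc3OC(=O)C(C)(C)C)coc2c1 | intermediate
13 | 5,2',4'-trihydroxy-7-prenyloxyisoflavone | CC(C)=CCOc1cc(O)c2c(=O)c(-c3ccc(O)cc3O)coc2c1 | target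

Total step count: 8. Longest linear sequence: 8 steps (from 1 to 13).

**Steps most likely to fail**

Step 4.
- What may go wrong: the carbene may be diverted before C-H insertion. A methoxy oxygen may attack it and then transfer methyl, the carbonyl oxygen of the 2'-pivalate may capture it, an aryl group may migrate (Wolff rearrangement), or it may dimerise.
- Fallback: this sets out from 6 and supplies C2 from a formyl equivalent instead of the methyl ether.
- BCl3 (CH2Cl2, -78 to 0 °C) removes one of the two carbonyl-flanking methyl groups through a boron chelate. This gives 1-(2-hydroxy-4,6-dimethoxyphenyl)-2-[2,4-bis(pivaloyloxy)phenyl]ethanone F1.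
- The methylene of F1 is then formylated under Vilsmeier-type conditions (DMF, BF3·OEt2, MsCl, 50 °C). Ring closure follows spontaneously, and the sequence rejoins the route at 9.

Step 6.
- What may go wrong: the unchelated 7-methyl ether needs long exposure to BBr3. This may strip the pivalates by acyl-oxygen cleavage, or cleavage at O7 may stay incomplete if the reaction is stopped early.
- Fallback: this sets out from 9, gives up ester protection, and relies on acidity differences.
- K2CO3 in MeOH frees ring B to give 2',4'-dihydroxy-5,7-dimethoxyisoflavone F2.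
- Excess BBr3 at rt then gives 5,7,2',4'-tetrahydroxyisoflavone F3.
- The monoanion of F3 is made with one equivalent of K2CO3 in DMF. It forms at 7-OH, the most acidic hydroxyl because it is a vinylogous acid of the C4 carbonyl.
- This monoanion is alkylated with one equivalent of 11, and the sequence comes back directly at 13.

Step 2.
- What may go wrong: the 2-pivaloyloxy oxygen may attack the activated carboxyl group (lactonisation with loss of the protecting group). The arene may also be trifluoroacetylated, or the acylation may reverse in acid.
- Fallback: this sets out from 4 and 2 and forms the C3-C1' bond instead of C4-C4a.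
- Compound 4 is acetylated (Ac2O, cat. Sc(OTf)3, MeNO2) to 1-(2,4,6-trimethoxyphenyl)ethanone F4.
- Purchased 4-bromoresorcinol is acylated with 2 under the conditions of step 1 to give 4-bromo-1,3-phenylene bis(pivalate) F5.
- Palladium-catalysed ketone alpha-arylation joins the two, using Pd(OAc)2, 2-dicyclohexylphosphino-2'-methylbiphenyl and K3PO4 in toluene at 80 °C. The sequence comes back at 6.

**Further compounds**
F1 | step 4 | 1-(2-hydroxy-4,6-dimethoxyphenyl)-2-[2,4-bis(pivaloyloxy)phenyl]ethanone | COc1cc(O)c(C(=O)Cc2ccc(OC(=O)C(C)(C)C)cc2OC(=O)C(C)(C)C)c(OC)c1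
F2 | step 6 | 2',4'-dihydroxy-5,7-dimethoxyisoflavone | COc1cc(OC)c2c(=O)c(-c3ccc(O)cc3O)coc2c1
F3 | step 6 | 5,7,2',4'-tetrahydroxyisoflavone | Oc1cc(O)c2c(=O)c(-c3ccc(O)cc3O)coc2c1
F4 | step 2 | 1-(2,4,6-trimethoxyphenyl)ethanone | CC(=O)c1c(OC)cc(OC)cc1OC
F5 | step 2 | 4-bromo-1,3-phenylene bis(pivalate) | Brc1ccc(OC(=O)C(C)(C)C)cc1OC(=O)C(C)(C)C
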